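Readings and results were computed for an exercise, noise included.

Time was what I counted in these flasks: how long partner can wait for substrate before it is lost.

| flask | substrate | partner | rival reagent | protic impurity | remark | time |
|---|---|---|---|---|---|---|
| south-east | 0.066 M | 0.099 M | 0.198 M | 1.32 mM | run made earlier |  |
| south-west | 0.092 M | 0.099 M | 0.198 M | 1.32 mM | run made earlier |  |
| north | 0.15 M | 0.099 M | 0.198 M | 1.32 mM | run made earlier |  |
| violet | 0.066 M | 0.0990 M | 0.198 M (fed, over 12 h) | 1.32 mM | all else is in the flask from the start; the feed brings no volume worth counting | 30 h |
| red | 0.066 M | 0.0990 M | 0.198 M | 1.32 mM | everything together at the start | 30 h |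
| amber | 0.066 M (fed, over 12 h) | 0.0990 M | 0.198 M | 1.32 mM | all else is in the flask from the start; the feed brings no volume worth counting | 30 h |
| green | 0.066 M (fed, over 3.0 h) | 0.0990 M | 0.198 M | 1.32 mM | all else is in the flask from the start; the feed brings no volume worth counting | 30 h |

| run | time / h | target / % | side product / % |
|---|---|---|---|
| south-east | 3.00 | 67.7 | 1.5 |
| south-east | 6.00 | 81.4 | 2.4 |
| south-east | 10.0 | 87.4 | 3.6 |
| south-east | 12.0 | 88.8 | 3.5 |
| south-east | 15.0 | 91.0 | 3.8 |
| south-east | 20.0 | 92.3 | 4.0 |
| south-west | 2.00 | 54.4 | 1.8 |
| south-west | 3.00 | 62.8 | 2.4 |
| south-west | 5.00 | 71.5 | 2.2 |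
| south-west | 8.00 | 77.3 | 3.4 |
| south-west | 15.0 | 82.4 | 4.9 |
| south-west | 25.0 | 85.3 | 6.2 |
| north | 1.50 | 41.3 | 1.4 |
| north | 5.00 | 57.0 | 3.4 |
| north | 8.00 | 58.6 | 4.6 |
| north | 12.0 | 59.4 | 5.7 |
| north | 20.0 | 58.9 | 9.1 |
| north | 25.0 | 59.4 | 10.2 |

(each reading ± 0.3 percentage points)

- the analysis behind the earlier runs scatters by 0.3 percentage points, standard deviation

* the best flask by share of target in target plus side product; "all alike" if 1.5 percentage points covers them all (violet / red / amber / green / all alike)
* share of target in target plus side product at the end, violet
* share of target in target plus side product at the end, red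
* share of target in target plus side product at the end, amber
* share of target in target plus side product at the end, green

The north run gave me a clock. Partner was the limiting reagent there, and target read 59.4% at 12.0 h and 59.4% at 25.0 h, so target had stopped short of what the partner charge allowed. The shortfall was a leak of partner:

c(partner) lost = 0.00990 M

The first north reading, put into the second-order law, gave the coupling constant:

k = 0.00163 L mol⁻¹ s⁻¹

I treated the leak as pseudo-first-order. Setting it against coupling over the north run gave a rate and the quantity I carried, the leak half-life, an estimate of the time in which partner halves by the leak under that first-order assumption: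

leak rate = k × c(partner) lost / ln(charged substrate / substrate left by coupling) = 0.0646 h⁻¹

leak half-life = 10.7 h

Then I turned the settings one by one. With everything together at the start, as in red, substrate halves against partner in 1.19 h, a shorter time than the leak half-life. Red repeats the south-east recipe, whose last reading gives a share of 95.8%.

Feeding substrate over 3.0 h, as in green, spans 0.280 leak half-lives, so I expected a modest loss of share. Feeding it over 12 h, as in amber, spans 1.12, so I expected a heavy loss.

Feeding rival reagent, as in violet, delivers 9.92% of it by the time substrate has halved. I expected less side product, assuming side product needs rival reagent, which no run tested.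

My order was violet, red, green, amber. The forecast gave the same order: 98.6%, 95.6%, 94.9%, 91.5%, with violet best. For red it differs slightly from my reading. On amber it said “slow substrate feed lets partner die first”.

The flasks gave 97.9% for violet, 95.6% for red, 93.5% for green and 88.7% for amber, and violet was best.

    substrate + partner → target (k = 0.00190 L mol⁻¹ s⁻¹)
    substrate + rival reagent → side product (k = 1.70 × 10⁻⁵ L mol⁻¹ s⁻¹)
    rival reagent + protic impurity → quenched reagent (k = 0.0470 L mol⁻¹ s⁻¹)
    2 partner → homo dimer (k = 2.50 × 10⁻⁴ L mol⁻¹ s⁻¹)

The scheme makes the leak second order in partner, so its half-life lengthens as partner falls, and at the charge its first half-life is 5.61 h, shorter than my leak half-life of 10.7 h. On that first half-life green's feed spanned 0.535 and amber's 2.14; red's share stood above green's, and green's above amber's. At 12.0 h, amber held 12.4% of its partner against 42.1% of its substrate, with 0.0253 M of homo dimer formed. Violet led amber by 9.2 percentage points, and that gap owes 7.1 points to the pairing of partner into homo dimer. With that step struck out, the gap between violet and amber stood at 2 points.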